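The numbers in the tables are calculated with constants of no real substance; scatter was added.

Of my two earlier runs, Thursday's held more solid reagent than Friday's, and the question was what ochre and red would give after 3.0 h.

| setting | Friday's | Thursday's | ochre | red |
|---|---|---|---|---|
| left-handed substrate | 0.50 M | 0.50 M | 0.50 M | 0.50 M |
| right-handed substrate | 0.50 M | 0.50 M | 0.50 M | 0.50 M |
| solid reagent | 0.69 M | 1.7 M | 1.25 M | 0.600 M |
| remark | run made earlier | run made earlier |  |  |
| time |  |  | 3.0 h | 3.0 h |

| run | time / min | right-handed substrate / % | left-handed substrate / % |
|---|---|---|---|
| Friday's | 12.0 | 48.7 | 45.3 |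
| Friday's | 30.0 | 44.4 | 41.7 |
| Friday's | 60.0 | 41.6 | 35.4 |
| Friday's | 90.0 | 38.5 | 32.4 |
| Friday's | 120 | 37.1 | 29.9 |
| Thursday's | 10.0 | 48.9 | 46.9 |
| Thursday's | 20.0 | 45.3 | 44.2 |
| Thursday's | 40.0 | 43.4 | 39.3 |
| Thursday's | 60.0 | 40.6 | 34.4 |
| Thursday's | 120 | 36.6 | 27.0 |

(scatter of a reading: 0.5 percentage points)

1. the flask that ends with the higher excess of right-handed substrate over left-handed substrate among what is left of the two, or "neither" when 2 percentage points or less lies between them (ochre / red / neither)
2. excess of right-handed substrate over left-handed substrate among what is left of the two at the end, ochre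
3. excess of right-handed substrate over left-handed substrate among what is left of the two at the end, red

- coupling partner is single-handed; left-handed substrate and right-handed substrate are mirror images of each other, charged as a racemate, each of them at the stated concentration
- solid, in amounts per volume of the solution: solid reagent
- at the start none of the solid reagent is in solution
- an excess is the difference of the two amounts in percent of their sum
- an excess is below zero if the other one leads
- the handed part of coupling partner does not stay in what it makes, so the products of the two hands are mirror images too

Yet at 60.0 min the gap G, right-handed substrate minus left-handed substrate, was 6.2 percentage points on Friday and 6.2 points on Thursday. By that reading, the extra solid had not widened G. In the next hour, though, Friday's G rose by 1 point and Thursday's by 3.4 points. So I read the charge as buying time, and took Friday's 0.69 M as used by about 60.0 min. That gave the supply rate u = 0.690 M h⁻¹, the solid used per hour while some remains. The supply time τ is the charge divided by u: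

τ, ochre = 1.81 h; τ, red = 0.870 h

Both are shorter than the run, so I took the solid as the limiting reagent. I then read G at τ from the runs, Friday's first-hour slope for red and Thursday's second-hour slope for ochre, and assumed that G stood there until the end:

G, ochre = 9 points; G, red = 5.4 points

Divided by Thursday's last sum of the two, 63.6%, read at 120 min and so earlier than the end of ochre and red, these gave me estimates of 14.1% for ochre and 8.48% for red.

The forecast said ochre, with 18% and 10.5%, both above mine, holding that “the solid acts through a saturated or dissolution-limited supply”.

The flasks gave ochre, with 15.2% and 8.11%, and the forecast held within its tolerance.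

    achiral form → waste (k = 7.80 × 10⁻⁶ s⁻¹)
    coupling partner + right-handed substrate → right-handed product (k = 9.10 × 10⁻⁶ L mol⁻¹ s⁻¹)
    left-handed substrate ⇌ achiral form (K = 0.560, k = 7.60 × 10⁻⁵ s⁻¹)
    right-handed substrate ⇌ achiral form (K = 0.560, k = 7.60 × 10⁻⁵ s⁻¹)
    solid reagent ⇌ coupling partner, rate k5*(cs5 - [coupling partner]) while solid is left; crystals form when [coupling partner] > cs5 (solubility = 0.180 M, k = 0.00510 s⁻¹)
    achiral form → side product (k = 1.40 × 10⁻⁴ s⁻¹)
    coupling partner + left-handed substrate → left-handed product (k = 3.60 × 10⁻⁴ L mol⁻¹ s⁻¹)
    2 coupling partner → self-condensation product (k = 0.00340 L mol⁻¹ s⁻¹)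

Ochre had 18.5% of its solid left at 1.50 h, where u leaves 17.2%. A neighbour of ochre, charged with 0.31 M of solid, has τ = 0.449 h, so Friday's slope gives G = 2.8 points, and the same sum gives 4.40%. That flask ended with 30.2% left-handed substrate, 33.5% right-handed substrate and an excess of 5.09%.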